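**Assumption:** the target has no stereocentre and no stereogenic double bond (each side-chain alkene ends in two identical methyl groups), so it is achiral and "single enantiomer" reduces to making the constitution shown.

**Retrosynthetic overview**
1. Target ⇐ its pentaacetate (mild methanolysis); all three prenyl groups ⇐ three allyl groups in one operation by triple olefin cross-metathesis with 2-methylbut-2-ene (key step; no prenyl halide is used anywhere).
2. C6 and C8 allyl groups ⇐ 5,7-bis(allyl ether) by tandem double aromatic Claisen rearrangement; the ring B methyl ethers are exchanged for acetates between Claisen and metathesis.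
3. Flavone ⇐ phloroglucinol + an α-allyl aroylacetate by a one-step thermal Mentzer pyrone annulation (forms C4–C4a and O1–C2, brings in the C3 allyl group), instead of the usual chalcone or Baker–Venkataraman sequence.
4. α-Allyl β-keto ester ⇐ 2,4,5-trimethoxybenzoic acid + ethyl pent-4-enoate (crossed Claisen condensation).
5. Ring order: rings A and B are bought; ring C is the only ring formed (step 2).

**Route**

Step 1
Reactants: 1 2,4,5-trimethoxybenzoic acid; 2 ethyl pent-4-enoate
Product: 5 ethyl 2-(2,4,5-trimethoxybenzoyl)pent-4-enoate (racemic), via lithium ester enolate 3 (not isolated), via acyl imidazole 4 (not isolated)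
Conditions: 1, CDI (1.1 equiv), THF, rt; added to 2 (3.3 equiv) + LiN(iPr)2 (3.3 equiv), THF, −78 °C to 0 °C; then 1 M aq. HCl
Reagents that add atoms: none
Why: Crossed Claisen condensation of an ester enolate with an N-acylimidazole: the acyl imidazole is an efficient C-acylating agent and the extra base parks the product as its enolate (one further equivalent is consumed by the imidazole N–H), while the new α-stereocentre is formed racemic and is erased when that carbon becomes sp2 C3 in step 2.

Step 2
Reactants: 5 ethyl 2-(2,4,5-trimethoxybenzoyl)pent-4-enoate; 6 phloroglucinol (anhydrous)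
Product: 9 3-allyl-5,7-dihydroxy-2-(2,4,5-trimethoxyphenyl)-4H-chromen-4-one, via acylketene 7 (not isolated), via aryl triketone 8 (not isolated)
Conditions: 6 (1.5 equiv), neat melt, 240 °C, N2 sweep (EtOH and H2O distil out), 20 min
Reagents that add atoms: none
Why: Mentzer pyrone synthesis: thermal loss of ethanol from 5 gives acylketene 7, which C-acylates the symmetric, very electron-rich phloroglucinol to triketone 8, whose ortho-phenol cyclodehydrates onto the aryl ketone to close ring C as the flavone (acid-free conditions disfavour the Pechmann coumarin), so ring C and the C3 allyl group arrive in one operation.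

Step 3
Reactants: 9 3-allyl-5,7-dihydroxy-2-(2,4,5-trimethoxyphenyl)-4H-chromen-4-one
Product: 10 3-allyl-5,7-bis(allyloxy)-2-(2,4,5-trimethoxyphenyl)-4H-chromen-4-one
Conditions: allyl bromide (4 equiv), Cs2CO3 (4 equiv), DMF, 50 °C
Reagents that add atoms: allyl bromide, C=CCBr
Why: Williamson etherification: Cs2CO3 in DMF with excess allyl bromide alkylates the acidic 7-OH and, on warming, the hydrogen-bonded 5-OH, and any C-allylation at C6 or C8 is productive because step 4 places allyl groups there anyway.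

Step 4
Reactants: 10 3-allyl-5,7-bis(allyloxy)-2-(2,4,5-trimethoxyphenyl)-4H-chromen-4-one
Product: 12 3,6,8-triallyl-5,7-dihydroxy-2-(2,4,5-trimethoxyphenyl)-4H-chromen-4-one, via monorearranged phenol 11 (not isolated)
Conditions: PhNEt2, 200 °C, sealed tube, argon
Reagents that add atoms: none
Why: Tandem aromatic Claisen rearrangement ([3,3]-sigmatropic): the 7-O-allyl group migrates to C8 and the 5-O-allyl group to C6, and because C6 and C8 are the only open positions of ring A every ortho or para (Claisen–Cope) pathway converges on the 6,8-diallyl diphenol, the amine solvent suppressing acid-catalysed ring closure of the ortho-allylphenols.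

Step 5
Reactants: 12 3,6,8-triallyl-5,7-dihydroxy-2-(2,4,5-trimethoxyphenyl)-4H-chromen-4-one
Product: 13 3,6,8-triallyl-5,7-dihydroxy-2-(2,4,5-trihydroxyphenyl)-4H-chromen-4-one
Conditions: BBr3 (8 equiv), CH2Cl2, −78 °C to 0 °C; then ice-water; crude product kept under argon
Reagents that add atoms: none
Why: Lewis-acid cleavage of aryl methyl ethers with BBr3: monosubstituted allyl groups tolerate BBr3 at or below 0 °C, unlike prenyl groups, which is why this step precedes the metathesis.

Step 6
Reactants: 13 3,6,8-triallyl-5,7-dihydroxy-2-(2,4,5-trihydroxyphenyl)-4H-chromen-4-one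
Product: 14 3,6,8-triallyl-2-(2,4,5-triacetoxyphenyl)-4-oxo-4H-chromene-5,7-diyl diacetate
Conditions: Ac2O (10 equiv), pyridine, DMAP (cat.), rt
Reagents that add atoms: acetic anhydride, CC(=O)OC(C)=O
Why: DMAP-catalysed acylation of all five phenols: it stops air oxidation of the hydroxyquinol ring B, makes the material soluble in CH2Cl2 and keeps free catechol-type phenols away from the ruthenium catalyst of step 7.

Step 7
Reactants: 14 3,6,8-triallyl-2-(2,4,5-triacetoxyphenyl)-4-oxo-4H-chromene-5,7-diyl diacetate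
Product: 15 3,6,8-tris(3-methylbut-2-en-1-yl)-2-(2,4,5-triacetoxyphenyl)-4-oxo-4H-chromene-5,7-diyl diacetate
Conditions: 2-methylbut-2-ene (large excess, co-solvent), second-generation Grubbs catalyst (H2IMes)(PCy3)Cl2Ru=CHPh (10 mol % in two portions), CH2Cl2, 40 °C, sealed tube
Reagents that add atoms: 2-methylbut-2-ene, CC=C(C)C
Why: Olefin cross-metathesis: each monosubstituted allyl alkene exchanges its CH2 terminus for the isopropylidene unit of the partner used in large excess, the trisubstituted prenyl products do not re-enter the cycle and propene leaves as a gas, so all three side chains are converted in one operation with no stereochemical issue.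

Step 8
Reactants: 15 3,6,8-tris(3-methylbut-2-en-1-yl)-2-(2,4,5-triacetoxyphenyl)-4-oxo-4H-chromene-5,7-diyl diacetate
Product: 16 5,7-dihydroxy-3,6,8-tris(3-methylbut-2-en-1-yl)-2-(2,4,5-trihydroxyphenyl)-4H-chromen-4-one
Conditions: K2CO3 (2 equiv), degassed MeOH–THF, 0 °C, argon; then AcOH
Reagents that add atoms: none
Why: Base-mediated transesterification (Zemplén-type methanolysis) of aryl acetates: it is fast at 0 °C, needs no acid that could cyclise the ortho-prenylphenols, and exclusion of oxygen protects the hydroxyquinol ring B.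

**Compound list**

1 | 2,4,5-trimethoxybenzoic acid | COc1cc(OC)c(OC)cc1C(=O)O | starting material
2 | ethyl pent-4-enoate | C=CCCC(=O)OCC | starting material
3 | lithium enolate of ethyl pent-4-enoate (lithium 1-ethoxypenta-1,4-dien-1-olate) | [Li]OC(OCC)=CCC=C | intermediate (not isolated)
4 | 1-(2,4,5-trimethoxybenzoyl)-1H-imidazole | COc1cc(OC)c(OC)cc1C(=O)n1ccnc1 | intermediate (not isolated)
5 | ethyl 2-(2,4,5-trimethoxybenzoyl)pent-4-enoate (racemic) | C=CCC(C(=O)OCC)C(=O)c1cc(OC)c(OC)cc1OC | intermediate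
6 | phloroglucinol (benzene-1,3,5-triol) | Oc1cc(O)cc(O)c1 | starting material
7 | 2-(2,4,5-trimethoxybenzoyl)penta-1,4-dien-1-one (allyl aroyl ketene) | C=CCC(=C=O)C(=O)c1cc(OC)c(OC)cc1OC | intermediate (not isolated)
8 | 2-allyl-1-(2,4,5-trimethoxyphenyl)-3-(2,4,6-trihydroxyphenyl)propane-1,3-dione (racemic) | C=CCC(C(=O)c1cc(OC)c(OC)cc1OC)C(=O)c1c(O)cc(O)cc1O | intermediate (not isolated)
9 | 3-allyl-5,7-dihydroxy-2-(2,4,5-trimethoxyphenyl)-4H-chromen-4-one | C=CCc1c(-c2cc(OC)c(OC)cc2OC)oc2cc(O)cc(O)c2c1=O | intermediate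
10 | 3-allyl-5,7-bis(allyloxy)-2-(2,4,5-trimethoxyphenyl)-4H-chromen-4-one | C=CCOc1cc(OCC=C)c2c(c1)oc(-c1cc(OC)c(OC)cc1OC)c(CC=C)c2=O | intermediate
11 | 3,8-diallyl-5-(allyloxy)-7-hydroxy-2-(2,4,5-trimethoxyphenyl)-4H-chromen-4-one | C=CCOc1cc(O)c(CC=C)c2oc(-c3cc(OC)c(OC)cc3OC)c(CC=C)c(=O)c12 | intermediate (not isolated)
12 | 3,6,8-triallyl-5,7-dihydroxy-2-(2,4,5-trimethoxyphenyl)-4H-chromen-4-one | C=CCc1c(O)c(CC=C)c2oc(-c3cc(OC)c(OC)cc3OC)c(CC=C)c(=O)c2c1O | intermediate
13 | 3,6,8-triallyl-5,7-dihydroxy-2-(2,4,5-trihydroxyphenyl)-4H-chromen-4-one | C=CCc1c(O)c(CC=C)c2oc(-c3cc(O)c(O)cc3O)c(CC=C)c(=O)c2c1O | intermediate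
14 | 3,6,8-triallyl-2-(2,4,5-triacetoxyphenyl)-4-oxo-4H-chromene-5,7-diyl diacetate | C=CCc1c(OC(C)=O)c(CC=C)c2oc(-c3cc(OC(C)=O)c(OC(C)=O)cc3OC(C)=O)c(CC=C)c(=O)c2c1OC(C)=O | intermediate
15 | 3,6,8-tris(3-methylbut-2-en-1-yl)-2-(2,4,5-triacetoxyphenyl)-4-oxo-4H-chromene-5,7-diyl diacetate | CC(C)=CCc1c(OC(C)=O)c(CC=C(C)C)c2oc(-c3cc(OC(C)=O)c(OC(C)=O)cc3OC(C)=O)c(CC=C(C)C)c(=O)c2c1OC(C)=O | intermediate
16 | 5,7-dihydroxy-3,6,8-tris(3-methylbut-2-en-1-yl)-2-(2,4,5-trihydroxyphenyl)-4H-chromen-4-one (CNP0243236.0) | CC(C)=CCc1c(O)c(CC=C(C)C)c2oc(-c3cc(O)c(O)cc3O)c(CC=C(C)C)c(=O)c2c1O | target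

**Totals**
Total step count: 8. Longest linear sequence: 8 steps (1 → 16); phloroglucinol 6 joins in step 2.

**Three steps most likely to fail**

Step 2 (Mentzer annulation with the α-allylated keto ester). The α-substituent slows acylketene formation and ring closure, and coumarin formation or thermal decarboxylation of 5 may dominate. The fallback sets out from 1 (with 6) and comes back at 10; it installs the C3 allyl group after ring C is closed.
- Acid 1 is activated with CDI to 4 as in step 1 and condensed with ethyl acetate (LiN(iPr)2, THF, −78 °C) to ethyl 3-oxo-3-(2,4,5-trimethoxyphenyl)propanoate F1.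
- F1 and 6 undergo the unsubstituted Mentzer annulation (neat, 240 °C) to 5,7-dihydroxy-2-(2,4,5-trimethoxyphenyl)-4H-chromen-4-one F2.
- Bis-O-allylation (allyl bromide, Cs2CO3, DMF, 50 °C) gives 5,7-bis(allyloxy)-2-(2,4,5-trimethoxyphenyl)-4H-chromen-4-one F3.
- Deprotonation at C3 with LiN(iPr)2 in THF at −78 °C gives 5,7-bis(allyloxy)-3-lithio-2-(2,4,5-trimethoxyphenyl)-4H-chromen-4-one F4 (not isolated), which is quenched with allyl bromide to give 10; the route resumes at step 4.

Step 4 (double Claisen rearrangement). At 200 °C the ortho-allylphenols may cyclise to dihydrobenzofurans or the 5-O-allyl group may be lost. The fallback sets out from 9 and comes back at 12, replacing the sigmatropic approach by halogenation and cross-coupling (step 3 is then not needed).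
- 9 is iodinated at the two phenol-activated ring A positions (NIS 2.1 equiv, DMF, 0 °C) to 3-allyl-5,7-dihydroxy-6,8-diiodo-2-(2,4,5-trimethoxyphenyl)-4H-chromen-4-one F5.
- A double Stille coupling (allyltributylstannane, Pd(PPh3)4, DMF, 90 °C) gives 12.

Step 5 (BBr3 demethylation in the presence of three allyl groups). The HBr formed may close the C6 and C8 allyl groups onto the neighbouring free phenols. The fallback sets out from 12 and comes back at 14; it changes the protecting-group order so that no free ortho-allylphenol is present during ether cleavage.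
- 12 is acetylated on the two ring A phenols (Ac2O, pyridine, DMAP, rt) to 3,6,8-triallyl-4-oxo-2-(2,4,5-trimethoxyphenyl)-4H-chromene-5,7-diyl diacetate F6.
- The ring B ethers are cleaved (BBr3, CH2Cl2, −78 °C to −20 °C) to 3,6,8-triallyl-4-oxo-2-(2,4,5-trihydroxyphenyl)-4H-chromene-5,7-diyl diacetate F7.
- Acetylation of the three new phenols (Ac2O, pyridine, DMAP) gives 14; any acetate lost in the boron step is restored here.

**Further compounds**

F1 | step 2 | ethyl 3-oxo-3-(2,4,5-trimethoxyphenyl)propanoate | CCOC(=O)CC(=O)c1cc(OC)c(OC)cc1OC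
F2 | step 2 | 5,7-dihydroxy-2-(2,4,5-trimethoxyphenyl)-4H-chromen-4-one | COc1cc(OC)c(-c2cc(=O)c3c(O)cc(O)cc3o2)cc1OC
F3 | step 2 | 5,7-bis(allyloxy)-2-(2,4,5-trimethoxyphenyl)-4H-chromen-4-one | C=CCOc1cc(OCC=C)c2c(c1)oc(-c1cc(OC)c(OC)cc1OC)cc2=O
F4 | step 2 | 5,7-bis(allyloxy)-3-lithio-2-(2,4,5-trimethoxyphenyl)-4H-chromen-4-one | [Li]c1c(-c2cc(OC)c(OC)cc2OC)oc2cc(OCC=C)cc(OCC=C)c2c1=O
F5 | step 4 | 3-allyl-5,7-dihydroxy-6,8-diiodo-2-(2,4,5-trimethoxyphenyl)-4H-chromen-4-one | C=CCc1c(-c2cc(OC)c(OC)cc2OC)oc2c(I)c(O)c(I)c(O)c2c1=O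
F6 | step 5 | 3,6,8-triallyl-4-oxo-2-(2,4,5-trimethoxyphenyl)-4H-chromene-5,7-diyl diacetate | C=CCc1c(OC(C)=O)c(CC=C)c2oc(-c3cc(OC)c(OC)cc3OC)c(CC=C)c(=O)c2c1OC(C)=O
F7 | step 5 | 3,6,8-triallyl-4-oxo-2-(2,4,5-trihydroxyphenyl)-4H-chromene-5,7-diyl diacetate | C=CCc1c(OC(C)=O)c(CC=C)c2oc(-c3cc(O)c(O)cc3O)c(CC=C)c(=O)c2c1OC(C)=O
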